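**Retrosynthetic overview**
1. Lettering: rings A, C and B are the benzo, pyranone and aryl rings of the 7-methoxyflavone unit. Rings D, F and E are the benzo, pyranone and 4-hydroxyphenyl rings of the 7''-hydroxyflavone unit.
2. Decisive feature: ring D (C4a''–C5''–C6''–C7''–C8''–C8a'') carries four adjacent substituents: C4'' on C4a'', O1'' on C8a'', C3' of ring B on C8'' and O7'' on C7''. The 3'–8'' biaryl bond therefore lies between two oxygens, and ring D is assembled around that bond rather than coupled to ring B.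
3. Ring D comes from the vinylketene derived from diazo enone 3 and aryl siloxyalkyne 7. The benzannulation forms C8a''–C8'', C7''–C6'' and C8a''–C4a'' and gives salicylate 12 with all four substituents in place.
4. Ring F: C4''–C3'' by Claisen condensation with ketone 15, then O1''–C2'' by acid cyclodehydration. Ring C: aryl bromide to terminal alkyne 20, then palladium-catalysed carbonylative annulation with iodophenol 21 (C4a–C4, C4–C3, O1–C2).
5. Rings are formed in the order D, F, C. Rings A, B and E are bought, and the two benzyl ethers are removed last.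

Key step: step 4

Assumption: the target SMILES gives no descriptor for the 3'–8'' biaryl axis, so the axis is treated as stereochemically undefined. The target has no stereocentre.

**Step 1**
Reactants: 1 methyl (E)-4-oxopent-2-enoate
Product: 3 methyl (E)-5-diazo-4-oxopent-2-enoate, via trifluoroacetyl diketone 2 (not isolated)
Conditions: LiN(SiMe3)2 (1.1 equiv), THF, −78 °C, slow addition of 1; CF3CO2CH2CF3, −78 °C; aq. HCl work-up; then MsN3, Et3N, H2O (1 equiv), MeCN, 25 °C
Reagents that add atoms: methanesulfonyl azide, CS(=O)(=O)N=[N+]=[N-]; 2,2,2-trifluoroethyl trifluoroacetate, O=C(OCC(F)(F)F)C(F)(F)F (its CF3CO group stands in 2 only)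
Why: Detrifluoroacetylative (Regitz-type) diazo transfer: slow addition of 1 to excess amide base deprotonates only the methyl group and keeps free enone scarce, the enolate is C-acylated to 2, and the sulfonyl azide then exchanges the CF3CO group for N2, the standard entry to diazomethyl enones that cannot be made by acylating diazomethane.

**Step 2**
Reactants: 4 5-bromo-2-methoxybenzaldehyde
Product: 5 4-bromo-2-ethynyl-1-methoxybenzene
Conditions: dimethyl (1-diazo-2-oxopropyl)phosphonate, K2CO3, MeOH, 25 °C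
Reagents that add atoms: dimethyl (1-diazo-2-oxopropyl)phosphonate, CC(=O)C(=[N+]=[N-])P(=O)(OC)OC
Why: Ohira–Bestmann variant of the Seyferth–Gilbert homologation: methanolysis frees the diazomethylphosphonate anion, which olefinates the aldehyde, and loss of N2 with a 1,2-hydrogen shift gives the terminal alkyne under conditions too mild to touch the aryl bromide.

**Step 3**
Reactants: 5 4-bromo-2-ethynyl-1-methoxybenzene
Product: 7 [(5-bromo-2-methoxyphenyl)ethynyloxy]triisopropylsilane, via lithium ynolate 6 (not isolated)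
Conditions: LiN(SiMe3)2 (2.1 equiv in all), tBuOOH (anhydrous), THF, −78 → 0 °C; then iPr3SiOTf, −78 → 0 °C
Reagents that add atoms: tert-butyl hydroperoxide, CC(C)(C)OO; triisopropylsilyl triflate, CC(C)[Si](C(C)C)(C(C)C)OS(=O)(=O)C(F)(F)F; lithium hexamethyldisilazide, [Li+].C[Si](C)(C)[N-][Si](C)(C)C (its lithium stands in 6 only)
Why: Electrophilic oxygenation of the lithium acetylide by LiOOtBu gives ynolate 6, which the bulky silyl triflate captures on oxygen rather than carbon; the amide base replaces butyllithium so that no bromine–lithium exchange can occur.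

**Step 4**
Reactants: 3 methyl (E)-5-diazo-4-oxopent-2-enoate; 7 [(5-bromo-2-methoxyphenyl)ethynyloxy]triisopropylsilane
Product: 12 methyl 3-(5-bromo-2-methoxyphenyl)-2-hydroxy-4-(triisopropylsilyloxy)benzoate, via vinylketene 8 (not isolated), via alkenylcyclobutenone 9 (not isolated), via dienylketene 10 (not isolated), via cyclohexadienone 11 (not isolated)
Conditions: 3 (1.4 equiv, added over 4 h), hν (365 nm LEDs), CH2Cl2, 25 °C; then toluene, 110 °C
Reagents that add atoms: none
Why: Light expels N2 from 3 and the alkenyl group shifts to the carbene carbon (Wolff rearrangement), so vinylketene 8 forms in the presence of 7 and adds to it in a [2+2] sense, making C8a''–C8'' and C7''–C6'' in cyclobutenone 9. On heating, 9 opens by a four-electron conrotatory process (breaking the old ketene bond C8a''–C6'') to dienylketene 10, and ring D closes by a six-electron disrotatory electrocyclisation that joins C8a'' to C4a'' and gives dienone 11, whose ester-acidified C4a''–H enolises to phenol 12. The reaction type is the Danheiser benzannulation in its diazo ketone form, for which alkenyl diazomethyl ketones and triisopropylsiloxyalkynes are the usual partners; the β-ester of 3 and the aryl group of 7 are new substituents on that known pair. The selectivity required is the orientation of the [2+2] step: the siloxy oxygen makes the aryl-bearing alkyne carbon the nucleophilic one, it attacks the ketene carbonyl carbon, and the aryl group therefore ends up between O1'' and O7''. The ester should raise the electrophilicity of 8, the opening of 9 is reversible so that only the geometry of 10 able to cyclise is drained, and the stereocentres of 9 and 11 vanish on aromatisation, so none has to be controlled. Light of 365 nm is absorbed by the diazo enone only, which spares the C–Br bond, and slow addition of 3 keeps the ketene dilute.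

**Step 5**
Reactants: 12 methyl 3-(5-bromo-2-methoxyphenyl)-2-hydroxy-4-(triisopropylsilyloxy)benzoate
Product: 13 methyl 4-(benzyloxy)-3-(5-bromo-2-methoxyphenyl)-2-hydroxybenzoate
Conditions: CsF (2 equiv), BnBr (1.05 equiv), DMF, 25 °C
Reagents that add atoms: benzyl bromide, BrCc1ccccc1
Why: Fluoride desilylation releases the more acidic 4-phenoxide, which undergoes Williamson benzylation in situ while the ester-chelated, aryl-flanked 2-OH stays free; the exchange is made because a silyl ether of the acidic O7'' phenol would not survive steps 7, 10 and 11.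

**Step 6**
Reactants: 13 methyl 4-(benzyloxy)-3-(5-bromo-2-methoxyphenyl)-2-hydroxybenzoate
Product: 14 methyl 4-(benzyloxy)-3-(5-bromo-2-methoxyphenyl)-2-(methoxymethoxy)benzoate
Conditions: NaH, MOMCl, DMF, 0 → 25 °C
Reagents that add atoms: chloromethyl methyl ether, COCCl
Why: Irreversible deprotonation breaks the chelate and the small, highly reactive chloromethyl ether alkylates the hindered phenoxide (Williamson type), so that no phenoxide can deactivate the ester in the next step.

**Step 7**
Reactants: 14 methyl 4-(benzyloxy)-3-(5-bromo-2-methoxyphenyl)-2-(methoxymethoxy)benzoate; 15 4'-benzyloxyacetophenone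
Product: 16 1-[4-(benzyloxy)-3-(5-bromo-2-methoxyphenyl)-2-(methoxymethoxy)phenyl]-3-[4-(benzyloxy)phenyl]propane-1,3-dione
Conditions: NaH (3 equiv), THF, 65 °C; aq. HCl work-up
Reagents that add atoms: none
Why: Crossed Claisen condensation of the sodium enolate of 15 with the non-enolisable ester 14 forms C4''–C3'' and is driven by deprotonation of the β-diketone, the classical way from 2,4-dialkoxybenzoates to flavone diketones.

**Step 8**
Reactants: 16 1-[4-(benzyloxy)-3-(5-bromo-2-methoxyphenyl)-2-(methoxymethoxy)phenyl]-3-[4-(benzyloxy)phenyl]propane-1,3-dione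
Product: 18 7-(benzyloxy)-2-[4-(benzyloxy)phenyl]-8-(5-bromo-2-methoxyphenyl)-4H-chromen-4-one, via free phenol diketone 17 (not isolated)
Conditions: conc. HCl, MeOH–THF, 60 °C
Reagents that add atoms: none
Why: Acid transfers the methoxymethyl group to methanol, the freed O1'' phenol of 17 adds to the aroyl carbonyl (six-membered hemiketal) and dehydration gives pyranone ring F, while benzyl ethers and the aryl bromide tolerate methanolic HCl.

**Step 9**
Reactants: 18 7-(benzyloxy)-2-[4-(benzyloxy)phenyl]-8-(5-bromo-2-methoxyphenyl)-4H-chromen-4-one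
Product: 19 7-(benzyloxy)-2-[4-(benzyloxy)phenyl]-8-{2-methoxy-5-[(trimethylsilyl)ethynyl]phenyl}-4H-chromen-4-one
Conditions: ethynyltrimethylsilane, PdCl2(PPh3)2 (5 mol %), CuI (10 mol %), Et3N–DMF, 80 °C, sealed tube
Reagents that add atoms: ethynyltrimethylsilane, C#C[Si](C)(C)C
Why: Sonogashira coupling at the only carbon–halogen bond of 18; heating makes up for the slower oxidative addition of the anisole-type bromide.

**Step 10**
Reactants: 19 7-(benzyloxy)-2-[4-(benzyloxy)phenyl]-8-{2-methoxy-5-[(trimethylsilyl)ethynyl]phenyl}-4H-chromen-4-one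
Product: 20 7-(benzyloxy)-2-[4-(benzyloxy)phenyl]-8-(5-ethynyl-2-methoxyphenyl)-4H-chromen-4-one
Conditions: K2CO3 (0.2 equiv), MeOH–THF, 25 °C
Reagents that add atoms: none
Why: Methoxide-catalysed protodesilylation of the alkynylsilane is fast at room temperature, where the pyranone ring is not opened.

**Step 11**
Reactants: 20 7-(benzyloxy)-2-[4-(benzyloxy)phenyl]-8-(5-ethynyl-2-methoxyphenyl)-4H-chromen-4-one; 21 2-iodo-5-methoxyphenol
Product: 23 7-(benzyloxy)-2-[4-(benzyloxy)phenyl]-8-[2-methoxy-5-(7-methoxy-4-oxo-4H-chromen-2-yl)phenyl]-4H-chromen-4-one, via ynone 22 (not isolated)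
Conditions: CO (10 bar), PdCl2(dppf) (5 mol %), Et2NH, DMF, 100 °C
Reagents that add atoms: carbon monoxide, [C-]#[O+]
Why: Carbonylative Sonogashira coupling with annulation: zerovalent palladium inserts into the C–I bond of 21, CO insertion and alkynylation give ynone 22, and reversible conjugate addition of diethylamine steers the phenol to the 6-endo closure that forms ring C with the methoxy group at C7; ring F is a flavone like the product and should tolerate the same medium.

**Step 12**
Reactants: 23 7-(benzyloxy)-2-[4-(benzyloxy)phenyl]-8-[2-methoxy-5-(7-methoxy-4-oxo-4H-chromen-2-yl)phenyl]-4H-chromen-4-one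
Product: 24 7-hydroxy-2-(4-hydroxyphenyl)-8-[2-methoxy-5-(7-methoxy-4-oxo-4H-chromen-2-yl)phenyl]-4H-chromen-4-one (CNP0121664.0)
Conditions: H2 (1 atm), Pd/C (10 %), THF–MeOH, 25 °C
Reagents that add atoms: none
Why: Catalytic hydrogenolysis cleaves both benzylic C–O bonds and leaves the two methyl ethers untouched, and at atmospheric pressure the conjugated C2–C3 bonds of flavones should not be reduced if hydrogen uptake is followed.

**Compound list**
1 | methyl (E)-4-oxopent-2-enoate | CC(=O)/C=C/C(=O)OC | starting material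
2 | methyl (E)-7,7,7-trifluoro-4,6-dioxohept-2-enoate | COC(=O)/C=C/C(=O)CC(=O)C(F)(F)F | intermediate
3 | methyl (E)-5-diazo-4-oxopent-2-enoate | COC(=O)/C=C/C(=O)C=[N+]=[N-] | intermediate
4 | 5-bromo-2-methoxybenzaldehyde | COc1ccc(Br)cc1C=O | starting material
5 | 4-bromo-2-ethynyl-1-methoxybenzene | COc1ccc(Br)cc1C#C | intermediate
6 | lithium 2-(5-bromo-2-methoxyphenyl)ethynolate | COc1ccc(Br)cc1C#C[O-].[Li+] | intermediate
7 | [(5-bromo-2-methoxyphenyl)ethynyloxy]triisopropylsilane | COc1ccc(Br)cc1C#CO[Si](C(C)C)(C(C)C)C(C)C | intermediate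
8 | methyl (2E)-5-oxopenta-2,4-dienoate | COC(=O)/C=C/C=C=O | intermediate
9 | methyl (E)-3-[3-(5-bromo-2-methoxyphenyl)-4-oxo-2-(triisopropylsilyloxy)cyclobut-2-en-1-yl]prop-2-enoate (racemic) | COC(=O)/C=C/C1C(=O)C(c2cc(Br)ccc2OC)=C1O[Si](C(C)C)(C(C)C)C(C)C | intermediate
10 | methyl (2E,4E)-6-(5-bromo-2-methoxyphenyl)-7-oxo-5-(triisopropylsilyloxy)hepta-2,4,6-trienoate | COC(=O)/C=C/C=C(/O[Si](C(C)C)(C(C)C)C(C)C)C(=C=O)c1cc(Br)ccc1OC | intermediate
11 | methyl 5-(5-bromo-2-methoxyphenyl)-6-oxo-4-(triisopropylsilyloxy)cyclohexa-2,4-diene-1-carboxylate (racemic) | COC(=O)C1C=CC(O[Si](C(C)C)(C(C)C)C(C)C)=C(c2cc(Br)ccc2OC)C1=O | intermediate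
12 | methyl 3-(5-bromo-2-methoxyphenyl)-2-hydroxy-4-(triisopropylsilyloxy)benzoate | COC(=O)c1ccc(O[Si](C(C)C)(C(C)C)C(C)C)c(-c2cc(Br)ccc2OC)c1O | intermediate
13 | methyl 4-(benzyloxy)-3-(5-bromo-2-methoxyphenyl)-2-hydroxybenzoate | COC(=O)c1ccc(OCc2ccccc2)c(-c2cc(Br)ccc2OC)c1O | intermediate
14 | methyl 4-(benzyloxy)-3-(5-bromo-2-methoxyphenyl)-2-(methoxymethoxy)benzoate | COCOc1c(C(=O)OC)ccc(OCc2ccccc2)c1-c1cc(Br)ccc1OC | intermediate
15 | 4'-benzyloxyacetophenone | CC(=O)c1ccc(OCc2ccccc2)cc1 | starting material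
16 | 1-[4-(benzyloxy)-3-(5-bromo-2-methoxyphenyl)-2-(methoxymethoxy)phenyl]-3-[4-(benzyloxy)phenyl]propane-1,3-dione | COCOc1c(C(=O)CC(=O)c2ccc(OCc3ccccc3)cc2)ccc(OCc2ccccc2)c1-c1cc(Br)ccc1OC | intermediate
17 | 1-[4-(benzyloxy)-3-(5-bromo-2-methoxyphenyl)-2-hydroxyphenyl]-3-[4-(benzyloxy)phenyl]propane-1,3-dione | Oc1c(C(=O)CC(=O)c2ccc(OCc3ccccc3)cc2)ccc(OCc2ccccc2)c1-c1cc(Br)ccc1OC | intermediate
18 | 7-(benzyloxy)-2-[4-(benzyloxy)phenyl]-8-(5-bromo-2-methoxyphenyl)-4H-chromen-4-one | COc1ccc(Br)cc1-c1c(OCc2ccccc2)ccc2c(=O)cc(-c3ccc(OCc4ccccc4)cc3)oc12 | intermediate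
19 | 7-(benzyloxy)-2-[4-(benzyloxy)phenyl]-8-{2-methoxy-5-[(trimethylsilyl)ethynyl]phenyl}-4H-chromen-4-one | COc1ccc(C#C[Si](C)(C)C)cc1-c1c(OCc2ccccc2)ccc2c(=O)cc(-c3ccc(OCc4ccccc4)cc3)oc12 | intermediate
20 | 7-(benzyloxy)-2-[4-(benzyloxy)phenyl]-8-(5-ethynyl-2-methoxyphenyl)-4H-chromen-4-one | COc1ccc(C#C)cc1-c1c(OCc2ccccc2)ccc2c(=O)cc(-c3ccc(OCc4ccccc4)cc3)oc12 | intermediate
21 | 2-iodo-5-methoxyphenol | COc1ccc(I)c(O)c1 | starting material
22 | 7-(benzyloxy)-2-[4-(benzyloxy)phenyl]-8-{5-[3-(2-hydroxy-4-methoxyphenyl)-3-oxoprop-1-yn-1-yl]-2-methoxyphenyl}-4H-chromen-4-one | COc1ccc(C(=O)C#Cc2ccc(OC)c(-c3c(OCc4ccccc4)ccc4c(=O)cc(-c5ccc(OCc6ccccc6)cc5)oc34)c2)c(O)c1 | intermediate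
23 | 7-(benzyloxy)-2-[4-(benzyloxy)phenyl]-8-[2-methoxy-5-(7-methoxy-4-oxo-4H-chromen-2-yl)phenyl]-4H-chromen-4-one | COc1ccc2c(=O)cc(-c3ccc(OC)c(-c4c(OCc5ccccc5)ccc5c(=O)cc(-c6ccc(OCc7ccccc7)cc6)oc45)c3)oc2c1 | intermediate
24 | 7-hydroxy-2-(4-hydroxyphenyl)-8-[2-methoxy-5-(7-methoxy-4-oxo-4H-chromen-2-yl)phenyl]-4H-chromen-4-one | COc1ccc2c(=O)cc(-c3ccc(OC)c(-c4c(O)ccc5c(=O)cc(-c6ccc(O)cc6)oc45)c3)oc2c1 | target

**Step count**
Total steps: 12. Longest linear sequence: 11 steps (steps 2 to 12, from 4).

**Steps most likely to fail**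

*Step 4.*
- The acceptor alkene may photoisomerise from E to Z before or after loss of N2, and the Z ketene could then close onto its own ester oxygen.
- The ketene may dimerise.
- The [2+2] step may be slow at an alkyne that carries an ortho-substituted aryl group.
- The siloxyalkyne may be hydrolysed by traces of acid or water.

The fallback buys ring D and makes the biaryl bond by Suzuki–Miyaura coupling. It sets out from 15 and comes back at 18. Commercial methyl 2,4-dihydroxybenzoate is iodinated between its two oxygens (I2, HIO3, aq. EtOH) to methyl 2,4-dihydroxy-3-iodobenzoate F1. Benzylation at the unchelated 4-OH (BnBr, K2CO3, acetone) gives methyl 4-(benzyloxy)-2-hydroxy-3-iodobenzoate F2. Protection (MOMCl, NaH, DMF) gives methyl 4-(benzyloxy)-3-iodo-2-(methoxymethoxy)benzoate F3. Claisen condensation with 15 under the conditions of step 7 gives 1-[4-(benzyloxy)-3-iodo-2-(methoxymethoxy)phenyl]-3-[4-(benzyloxy)phenyl]propane-1,3-dione F4. Methanolic HCl as in step 8 gives 7-(benzyloxy)-2-[4-(benzyloxy)phenyl]-8-iodo-4H-chromen-4-one F5. Coupling with commercial (5-bromo-2-methoxyphenyl)boronic acid (Pd(PPh3)4, Na2CO3, DME–H2O, 80 °C), in which the C–I bond reacts ahead of C–Br, gives 18.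

*Step 1.*
- The lithium enolate may add in conjugate fashion to unreacted enone, which leads to oligomerisation.
- The diazo group of one molecule may undergo dipolar cycloaddition to the doubly activated alkene of another during concentration or storage.

The fallback carries the ester carbon through the benzannulation as an acetal and oxidises it afterwards. It sets out from 7 and comes back at 12. Wittig reaction of commercial 2,2-dimethoxyacetaldehyde with 1-(triphenylphosphoranylidene)propan-2-one (CH2Cl2) gives (E)-5,5-dimethoxypent-3-en-2-one F6, an ordinary enone. The diazo transfer of step 1 converts it into (E)-1-diazo-5,5-dimethoxypent-3-en-2-one F7. Irradiation of F7 with 7 under the conditions of step 4 gives 2-(5-bromo-2-methoxyphenyl)-6-(dimethoxymethyl)-3-(triisopropylsilyloxy)phenol F8. Mild hydrolysis (pyridinium tosylate, acetone–H2O) gives 3-(5-bromo-2-methoxyphenyl)-2-hydroxy-4-(triisopropylsilyloxy)benzaldehyde F9. Pinnick oxidation (NaClO2, NaH2PO4, 2-methylbut-2-ene, tBuOH–H2O) gives 3-(5-bromo-2-methoxyphenyl)-2-hydroxy-4-(triisopropylsilyloxy)benzoic acid F10. Esterification with Me3SiCHN2 (toluene–MeOH, 0 °C) gives 12.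

*Step 11.*
- Diethylamine may capture the acylpalladium intermediate (aminocarbonylation).
- Coupling may occur without CO uptake and be followed by 5-endo closure.
- The ynone may close in the 5-exo mode.

The fallback brings the carbonyl carbon in with the acyl partner, so that no CO gas is needed. It sets out from 20 and comes back at 23. Commercial 2-hydroxy-4-methoxybenzoic acid is acetylated (Ac2O, pyridine) to 2-acetoxy-4-methoxybenzoic acid F11. Oxalyl chloride with catalytic DMF in CH2Cl2 converts it into 2-acetoxy-4-methoxybenzoyl chloride F12. Acyl Sonogashira coupling of F12 with 20 (PdCl2(PPh3)2, CuI, Et3N, THF, 25 °C) gives 2-[3-(3-{7-(benzyloxy)-2-[4-(benzyloxy)phenyl]-4-oxo-4H-chromen-8-yl}-4-methoxyphenyl)prop-2-ynoyl]-5-methoxyphenyl acetate F13. Diethylamine in EtOH–THF at 60 °C removes the acetate, passes through 22 and closes ring C in the 6-endo mode to 23.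

**Further compounds**
F1 | step 4 | methyl 2,4-dihydroxy-3-iodobenzoate | COC(=O)c1ccc(O)c(I)c1O
F2 | step 4 | methyl 4-(benzyloxy)-2-hydroxy-3-iodobenzoate | COC(=O)c1ccc(OCc2ccccc2)c(I)c1O
F3 | step 4 | methyl 4-(benzyloxy)-3-iodo-2-(methoxymethoxy)benzoate | COCOc1c(C(=O)OC)ccc(OCc2ccccc2)c1I
F4 | step 4 | 1-[4-(benzyloxy)-3-iodo-2-(methoxymethoxy)phenyl]-3-[4-(benzyloxy)phenyl]propane-1,3-dione | COCOc1c(C(=O)CC(=O)c2ccc(OCc3ccccc3)cc2)ccc(OCc2ccccc2)c1I
F5 | step 4 | 7-(benzyloxy)-2-[4-(benzyloxy)phenyl]-8-iodo-4H-chromen-4-one | O=c1cc(-c2ccc(OCc3ccccc3)cc2)oc2c(I)c(OCc3ccccc3)ccc12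
F6 | step 1 | (E)-5,5-dimethoxypent-3-en-2-one | CC(=O)/C=C/C(OC)OC
F7 | step 1 | (E)-1-diazo-5,5-dimethoxypent-3-en-2-one | COC(OC)/C=C/C(=O)C=[N+]=[N-]
F8 | step 1 | 2-(5-bromo-2-methoxyphenyl)-6-(dimethoxymethyl)-3-(triisopropylsilyloxy)phenol | COC(OC)c1ccc(O[Si](C(C)C)(C(C)C)C(C)C)c(-c2cc(Br)ccc2OC)c1O
F9 | step 1 | 3-(5-bromo-2-methoxyphenyl)-2-hydroxy-4-(triisopropylsilyloxy)benzaldehyde | O=Cc1ccc(O[Si](C(C)C)(C(C)C)C(C)C)c(-c2cc(Br)ccc2OC)c1O
F10 | step 1 | 3-(5-bromo-2-methoxyphenyl)-2-hydroxy-4-(triisopropylsilyloxy)benzoic acid | OC(=O)c1ccc(O[Si](C(C)C)(C(C)C)C(C)C)c(-c2cc(Br)ccc2OC)c1O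
F11 | step 11 | 2-acetoxy-4-methoxybenzoic acid | COc1ccc(C(=O)O)c(OC(C)=O)c1
F12 | step 11 | 2-acetoxy-4-methoxybenzoyl chloride | COc1ccc(C(=O)Cl)c(OC(C)=O)c1
F13 | step 11 | 2-[3-(3-{7-(benzyloxy)-2-[4-(benzyloxy)phenyl]-4-oxo-4H-chromen-8-yl}-4-methoxyphenyl)prop-2-ynoyl]-5-methoxyphenyl acetate | COc1ccc(C(=O)C#Cc2ccc(OC)c(-c3c(OCc4ccccc4)ccc4c(=O)cc(-c5ccc(OCc6ccccc6)cc5)oc34)c2)c(OC(C)=O)c1
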